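Friday's, Tuesday's, Thursday's and Wednesday's charge the same amounts of G and E; they differ in how these go in, and Wednesday's also in its temperature during the addition.

| flask | G | E | temperature | remark | time |
|---|---|---|---|---|---|
| summer | 10 mM | 50 mM | 45 °C | run made earlier |  |
| autumn | 10 mM | 25 mM | 56 °C | run made earlier |  |
| midnight | 10 mM | 100 mM | 45 °C | run made earlier |  |
| spring | 15 mM | 50 mM | 56 °C | run made earlier |  |
| Friday's | 10 mM | 50.0 mM (in portions, 3, over 50 min) | 50 °C | first portion at the start, last at 50 min | 2.0 h |
| Tuesday's | 10 mM (fed, over 50 min) | 50.0 mM | 50 °C | all else is in the flask from the start; the feed brings no volume worth counting | 2.0 h |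
| Thursday's | 10 mM | 50.0 mM | 50 °C | everything together at the start | 2.0 h |
| Wednesday's | 10 mM (fed, over 50 min) | 50.0 mM |  | the addition at 10 °C, then warmed to 50 °C; the feed brings no volume worth counting | 2.0 h |

- summer (time / min: D / %): 6.00: 5.3; 20.0: 12.1; 30.0: 15.9; 50.0: 22.6; 80.0: 27.8; 90.0: 28.4; 120: 31.8
- autumn (time / min: D / %): 8.00: 6.7; 12.0: 10.6; 20.0: 16.5; 25.0: 17.1; 40.0: 26.2; 60.0: 33.5; 90.0: 38.4
- midnight (time / min: D / %): 5.00: 5.9; 15.0: 14.0; 25.0: 16.6; 40.0: 20.1; 60.0: 20.8; 80.0: 20.5; 90.0: 20.6
- spring (time / min: D / %): 20.0: 21.4; 40.0: 30.9; 60.0: 37.4; 80.0: 39.4; 90.0: 41.0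

(scatter of a reading: 1 percentage point)

- percent here means G units held: one L counts as two
- what is said of D includes L
- steps that have been proposed: G + E -> D; G + 2 E -> Q; G + D <-> L; E -> J
- in an amount of D, one L counts as one D

* which flask leads in amount of D, in percent of the G charged ("all alike" within 1.5 percentage points) (Friday's / Tuesday's / Thursday's / Wednesday's / all alike)
* how much D is there at the end, in percent of the G charged: Friday's
* how much D is there at the end, in percent of the G charged: Tuesday's
* how much D is there at the end, in percent of the G charged: Thursday's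
* how much D is there at the end, in percent of the G charged: Wednesday's

A molecule of G reaches a fork: with one E it goes to D, with two E to Q. By these proposed steps, the share of G going to D is s = E\*/(E\* + [E]), where [E] is the E that G meets.

The midnight run levels at 20.6 % of D. Its mean [E] is about 91.0 mM, so the reading gives E\* = 23.6 mM. This E\* is the crossover concentration, the [E] of even chances, a selectivity factor. My reckoning carries it unchanged to 50 °C.

In Thursday's, [E] averages about 41.6 mM, so s = 36.2 %.

Friday's I split into two legs, taking half of G through each. Before the last portion, E charged averages 25.0 mM, giving 48.6 %. After it, about 42.4 mM stands, giving 35.8 %. The mean is 42.2 %, more than Thursday's. That is a share of reacted G, not an end amount, so it is not the forecast's figure.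

The forecast names Friday's, with 38 % for Friday's, 32.5 % for Tuesday's, 34 % for Thursday's and 30.5 % for Wednesday's: “portioned E stays low early, so selectivity is better”.

Friday's ends with 40.6 % of D, more than Thursday's 36.1 %, Tuesday's 34.2 % and Wednesday's 31.2 %.

    G + E → D (k = 16.0 L mol⁻¹ h⁻¹, Ea = 67.0 kJ mol⁻¹)
    G + 2 E → Q (k = 610 L² mol⁻² h⁻¹, Ea = 52.0 kJ mol⁻¹)
    G + D ⇌ L, settled at all times (K = 39.0 L mol⁻¹, ΔH = 22.0 kJ mol⁻¹)
    E → J (k = 0.0130 h⁻¹, Ea = 109 kJ mol⁻¹)
    (constants at 50 °C)

Friday's D has moved 5 points at an E charge of 28.4 mM or 93.6 mM, with the other amounts and the time held. Just before Friday's last portion, D stood at 22.3 % and Q at 19.8 %. Through E\*, that ratio gives a met [E] of 21.0 mM, less than the 25.0 mM taken.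

The neighbour of Friday's charged with 20 mM of E, on the same two legs, gets 70.3 % and 63.6 %, a share of 66.9 %. Computed, it ends with D 29.7 %, Q 15.3 % and G 50.1 %, a share of 66.0 % of D in D plus Q.

The runs were generated by integration from invented constants; noise was put on by code.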